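**Assumption:** the SMILES is read as the (5E,7Z,12R,14Z) isomer; prostanoid numbering is used in the text (C1 = ester carbon, C8/C12 = ring carbons carrying the chains, C9 = ketone, C10 = C–Br). In step 4 the sense of induction must be fixed by a first screen; both catalyst antipodes are available.

## Retrosynthetic overview

1. Target 20 ⇒ 12-O-acetylation plus a 7Z exocyclic alkene made by anti-aldol / anti-elimination from hydroxy enone 12 and enal 15.
2. 12 ⇒ Stork–Danheiser carbonyl transposition of the α′-ketol 10, with bromine already on the ring.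
3. 10 ⇒ key C12–O bond: enantioconvergent catalytic asymmetric hydroxylation of the silyl dienol ether of rac-6.
4. 6 ⇒ α′-alkylation of bromo vinylogous ester 4 with (Z)-octenyl bromide 2; 15 ⇒ cross-metathesis of 13 with 14.
5. Ring order: the only ring is bought as 3-ethoxycyclopent-2-enone 3; no ring is formed in the route.

## Route

Step 1
Reactants: 1 (2Z)-oct-2-en-1-ol
Product: 2 (2Z)-1-bromooct-2-ene
Conditions: PBr3 (0.4 equiv), pyridine (cat.), Et2O, −20 → 0 °C
Reagents that add atoms: phosphorus tribromide, BrP(Br)Br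
Why: PBr3 bromination of a primary allylic alcohol is an SN2 displacement on the phosphite ester at low temperature, so no allyl cation forms and the Z alkene is kept; no stereocentre is involved.

Step 2
Reactants: 3 3-ethoxycyclopent-2-en-1-one
Product: 4 2-bromo-3-ethoxycyclopent-2-en-1-one
Conditions: NBS (1.05 equiv), CH2Cl2, 0 °C → rt
Reagents that add atoms: N-bromosuccinimide, O=C1CCC(=O)N1Br
Why: Electrophilic bromination of a vinylogous ester occurs at C2, the nucleophilic α-carbon of the push–pull enol ether (Br+ addition, then loss of H+), leaving the α′ and γ CH2 groups untouched.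

Step 3
Reactants: 4 2-bromo-3-ethoxycyclopent-2-en-1-one, 2 (2Z)-1-bromooct-2-ene
Product: 6 rac-2-bromo-3-ethoxy-5-[(2Z)-oct-2-en-1-yl]cyclopent-2-en-1-one, via lithium enolate 5 (not isolated)
Conditions: LDA (1.05 equiv), THF, −78 °C; then 2 (1.2 equiv), DMPU, −78 → −30 °C
Reagents that add atoms: none
Why: Stork–Danheiser kinetic α′-alkylation: LDA removes the C5–H next to the carbonyl (not the γ-H) and the lithium enolate displaces the primary allylic bromide by SN2 with the Z alkene intact; the new C5 centre is racemic and is erased in step 4.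

Step 4
Reactants: 6 rac-2-bromo-3-ethoxy-5-[(2Z)-oct-2-en-1-yl]cyclopent-2-en-1-one
Product: 10 (5S)-2-bromo-3-ethoxy-5-hydroxy-5-[(2Z)-oct-2-en-1-yl]cyclopent-2-en-1-one, via lithium enolate 7 (not isolated), via triethylsilyl dienol ether 8 (not isolated), via silyloxy epoxide 9 (not isolated)
Conditions: LDA (1.1 equiv), THF, −78 °C; Et3SiCl, −78 → 0 °C; pentane filtration, solvent switch; Shi-type fructose-derived chiral ketone (30 mol %), Oxone, K2CO3, Bu4NHSO4, MeCN–DMM/aq. buffer (pH 10), −10 °C; aq. citric acid work-up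
Reagents that add atoms: Oxone (potassium peroxymonosulfate), [K+].[O-]S(=O)(=O)OO
Why: Proposed new method: catalytic enantioselective Rubottom-type oxygen transfer to a tetrasubstituted, cross-conjugated 2-silyloxycyclopentadiene — α′-enolisation/silylation flattens C5 of rac-6 (enantioconvergent), the chiral dioxirane formed from the ketone catalyst and Oxone epoxidises the most electron-rich C1=C5 bond through a spiro transition state that tells the flat bromo-enol-ether edge of the diene from its silyloxy/chain edge, and hydrolytic collapse of silyloxy epoxide 9 gives the tertiary α′-ketol, so the C–O bond of the future C12 and its configuration (5S here = 12R in the target) are made in the oxygen-transfer event; closest known reaction type: Shi dioxirane epoxidation of trisubstituted silyl enol ethers and enol esters to α-hydroxy ketones (asymmetric Rubottom oxidation).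

Step 5
Reactants: 10 (5S)-2-bromo-3-ethoxy-5-hydroxy-5-[(2Z)-oct-2-en-1-yl]cyclopent-2-en-1-one
Product: 12 (4S)-2-bromo-4-hydroxy-4-[(2Z)-oct-2-en-1-yl]cyclopent-2-en-1-one, via diol 11 (not isolated)
Conditions: DIBAL-H (2.5 equiv), CH2Cl2, −78 °C; then 1 M HCl, THF, 0 °C → rt
Reagents that add atoms: water, O
Why: Stork–Danheiser 1,3-carbonyl transposition: 1,2-reduction of the vinylogous ester, then acid-promoted loss of the new allylic OH through the ethoxy-stabilised allyl cation and hydrolysis, moves the carbonyl to the former C3 with Br on the α-carbon, while the tertiary carbinol is never ionised and keeps its configuration.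

Step 6
Reactants: 13 methyl hex-5-enoate, 14 (2E)-but-2-enal
Product: 15 methyl (5E)-7-oxohept-5-enoate
Conditions: Hoveyda–Grubbs II (2.5 mol %), 14 (4 equiv), CH2Cl2, 40 °C
Reagents that add atoms: none
Why: Olefin cross-metathesis of a terminal alkene with an electron-poor enal partner is selective for the cross product and gives the E enal under thermodynamic control, driven by loss of propene.

Step 7
Reactants: 12 (4S)-2-bromo-4-hydroxy-4-[(2Z)-oct-2-en-1-yl]cyclopent-2-en-1-one, 15 methyl (5E)-7-oxohept-5-enoate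
Product: 17 methyl (5E,7R)-7-[(1S,5S)-3-bromo-5-hydroxy-5-[(2Z)-oct-2-en-1-yl]-2-oxocyclopent-3-en-1-yl]-7-hydroxyhept-5-enoate (7,8-anti; its 7,8-anti partner (7S,1′R) forms alongside and is carried on), via boron enolate 16 (not isolated)
Conditions: (c-Hex)2BCl (2.3 equiv), Et3N (2.6 equiv), Et2O, −78 → 0 °C; 15 (1.3 equiv), −78 → −20 °C; MeOH/pH 7 buffer work-up (no peroxide)
Reagents that add atoms: none
Why: Boron aldol reaction (dicyclohexylboron enolate): the ring-locked E(O)-enolate adds 1,2 to the enal through a Zimmerman–Traxler chair to give the 7,8-anti adduct (C7 and C8 set here; the face relative to C12 is immaterial because both 7,8-anti diastereomers give the same alkene in step 8), the tertiary OH being masked in situ as its borinate.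

Step 8
Reactants: 17 methyl (5E,7R)-7-[(1S,5S)-3-bromo-5-hydroxy-5-[(2Z)-oct-2-en-1-yl]-2-oxocyclopent-3-en-1-yl]-7-hydroxyhept-5-enoate
Product: 20 methyl (5E,7Z)-7-[(5R)-5-(acetyloxy)-3-bromo-5-[(2Z)-oct-2-en-1-yl]-2-oxocyclopent-3-en-1-ylidene]hept-5-enoate, via mesylate 18 (not isolated), via dienol 19 (not isolated)
Conditions: MsCl (1.15 equiv), Et3N (4 equiv), CH2Cl2, −78 → −20 °C; then Ac2O (5 equiv), DMAP (0.3 equiv), 0 °C → rt, dark
Reagents that add atoms: acetic anhydride, CC(=O)OC(C)=O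
Why: Mesylation of the secondary allylic alcohol, then base-induced anti-periplanar E2 elimination of the 7,8-anti β-mesyloxy ketone (H8 and OMs anti places C6 syn to the C9 carbonyl), gives the 7Z exocyclic alkene — elimination into the ring is impossible at quaternary C12 — and DMAP-catalysed acyl transfer then acetylates the tertiary alcohol without touching the stereocentre.

## Compound list

1 | (2Z)-oct-2-en-1-ol | CCCCC/C=C\CO | starting material
2 | (2Z)-1-bromooct-2-ene | CCCCC/C=C\CBr | intermediate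
3 | 3-ethoxycyclopent-2-en-1-one | CCOC1=CC(=O)CC1 | starting material
4 | 2-bromo-3-ethoxycyclopent-2-en-1-one | CCOC1=C(Br)C(=O)CC1 | intermediate
5 | lithium 5-bromo-4-ethoxycyclopenta-1,4-dien-1-olate (α′-enolate of 4, not isolated) | [Li+].[O-]C1=CCC(OCC)=C1Br | intermediate
6 | rac-2-bromo-3-ethoxy-5-[(2Z)-oct-2-en-1-yl]cyclopent-2-en-1-one | CCCCC/C=C\CC1CC(OCC)=C(Br)C1=O | intermediate
7 | lithium 5-bromo-4-ethoxy-2-[(2Z)-oct-2-en-1-yl]cyclopenta-1,4-dien-1-olate (not isolated) | [Li+].CCCCC/C=C\CC1=C([O-])C(Br)=C(OCC)C1 | intermediate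
8 | ({5-bromo-4-ethoxy-2-[(2Z)-oct-2-en-1-yl]cyclopenta-1,4-dien-1-yl}oxy)triethylsilane (not isolated) | CCCCC/C=C\CC1=C(O[Si](CC)(CC)CC)C(Br)=C(OCC)C1 | intermediate
9 | (1R,5S)-2-bromo-3-ethoxy-5-[(2Z)-oct-2-en-1-yl]-1-[(triethylsilyl)oxy]-6-oxabicyclo[3.1.0]hex-2-ene (not isolated) | CCCCC/C=C\C[C@]12CC(OCC)=C(Br)[C@@]1(O[Si](CC)(CC)CC)O2 | intermediate
10 | (5S)-2-bromo-3-ethoxy-5-hydroxy-5-[(2Z)-oct-2-en-1-yl]cyclopent-2-en-1-one | CCCCC/C=C\C[C@@]1(O)C(=O)C(Br)=C(OCC)C1 | intermediate
11 | (1S)-3-bromo-4-ethoxy-1-[(2Z)-oct-2-en-1-yl]cyclopent-3-ene-1,2-diol (C2 epimers, not isolated) | CCCCC/C=C\C[C@@]1(O)C(O)C(Br)=C(OCC)C1 | intermediate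
12 | (4S)-2-bromo-4-hydroxy-4-[(2Z)-oct-2-en-1-yl]cyclopent-2-en-1-one | CCCCC/C=C\C[C@@]1(O)C=C(Br)C(=O)C1 | intermediate
13 | methyl hex-5-enoate | COC(=O)CCCC=C | starting material
14 | (2E)-but-2-enal (crotonaldehyde) | C/C=C/C=O | starting material
15 | methyl (5E)-7-oxohept-5-enoate | COC(=O)CCC/C=C/C=O | intermediate
16 | {[(1S)-3-bromo-1-[(2Z)-oct-2-en-1-yl]cyclopenta-2,4-diene-1,4-diyl]bis(oxy)}bis(dicyclohexylborane) (O12-borinate boron enolate, not isolated) | CCCCC/C=C\C[C@@]1(OB(C2CCCCC2)C2CCCCC2)C=C(Br)C(OB(C2CCCCC2)C2CCCCC2)=C1 | intermediate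
17 | methyl (5E,7R)-7-[(1S,5S)-3-bromo-5-hydroxy-5-[(2Z)-oct-2-en-1-yl]-2-oxocyclopent-3-en-1-yl]-7-hydroxyhept-5-enoate (7,8-anti aldol, drawn diastereomer) | CCCCC/C=C\C[C@@]1(O)C=C(Br)C(=O)[C@H]1[C@H](O)/C=C/CCCC(=O)OC | intermediate
18 | methyl (5E,7R)-7-[(1S,5S)-3-bromo-5-hydroxy-5-[(2Z)-oct-2-en-1-yl]-2-oxocyclopent-3-en-1-yl]-7-[(methylsulfonyl)oxy]hept-5-enoate (not isolated) | CCCCC/C=C\C[C@@]1(O)C=C(Br)C(=O)[C@H]1[C@H](OS(C)(=O)=O)/C=C/CCCC(=O)OC | intermediate
19 | methyl (5E,7Z)-7-[(5R)-3-bromo-5-hydroxy-5-[(2Z)-oct-2-en-1-yl]-2-oxocyclopent-3-en-1-ylidene]hept-5-enoate (not isolated) | CCCCC/C=C\C[C@@]1(O)C=C(Br)C(=O)/C1=C\C=C\CCCC(=O)OC | intermediate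
20 | methyl (5E,7Z)-7-[(5R)-5-(acetyloxy)-3-bromo-5-[(2Z)-oct-2-en-1-yl]-2-oxocyclopent-3-en-1-ylidene]hept-5-enoate | CCCCC/C=C\C[C@@]1(OC(C)=O)C=C(Br)C(=O)/C1=C\C=C\CCCC(=O)OC | target

## Step count and risks

Total steps: 8. Longest linear sequence: 6 (steps 2, 3, 4, 5, 7, 8, from 3).

Three steps most likely to fail:

**Step 4 (proposed new step).** The ee on a tetrasubstituted silyl dienol ether is unproven, and the diene may hydrolyse or isomerise before oxidation. The fallback uses known reagent-controlled chemistry; it sets out from 6 and returns at 10. 6 is deprotonated with NaHMDS (THF, −78 °C) to sodium 5-bromo-4-ethoxy-2-[(2Z)-oct-2-en-1-yl]cyclopenta-1,4-dien-1-olate F1. F1 is hydroxylated with a stoichiometric enantiopure [(8,8-dichlorocamphoryl)sulfonyl]oxaziridine (Davis enolate hydroxylation, antipode chosen for the S ketol). NH4Cl quench gives 10, polished by chiral SFC if needed.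

**Step 7.** The anti selectivity of the boron aldol on an α-bromo enone carrying a free tertiary OH may fall short. The fallback sets out from 12 and returns at 17. 12 is silylated (TMSCl, imidazole) to (4S)-2-bromo-4-[(2Z)-oct-2-en-1-yl]-4-[(trimethylsilyl)oxy]cyclopent-2-en-1-one F2. LDA (THF, −78 °C) gives lithium (3S)-5-bromo-3-[(2Z)-oct-2-en-1-yl]-3-[(trimethylsilyl)oxy]cyclopenta-1,4-dien-1-olate F3. A kinetic lithium aldol with 15 (5 min, AcOH quench) gives methyl (5E,7R)-7-[(1S,5S)-3-bromo-5-[(2Z)-oct-2-en-1-yl]-2-oxo-5-[(trimethylsilyl)oxy]cyclopent-3-en-1-yl]-7-hydroxyhept-5-enoate F4, the anti adducts being separated from syn by chromatography. Citric acid/MeOH removes the silyl group to give 17.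

**Step 8.** The mesylate may eliminate by E1cB rather than anti E2, eroding 7Z, and DMAP may isomerise 7Z to 7E. The fallback sets out from 17 and returns at 20. 17 is treated with excess Ac2O/DMAP/Et3N at rt: acetylation, non-stereospecific loss of acetic acid and acetylation of O12 give 20 together with methyl (5E,7E)-7-[(5R)-5-(acetyloxy)-3-bromo-5-[(2Z)-oct-2-en-1-yl]-2-oxocyclopent-3-en-1-ylidene]hept-5-enoate F5. The two are separated by HPLC, and F5 is re-equilibrated photochemically (350 nm, benzene) and recycled to 20.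

## Further compounds

F1 | step 4 | sodium 5-bromo-4-ethoxy-2-[(2Z)-oct-2-en-1-yl]cyclopenta-1,4-dien-1-olate | [Na+].CCCCC/C=C\CC1=C([O-])C(Br)=C(OCC)C1
F2 | step 7 | (4S)-2-bromo-4-[(2Z)-oct-2-en-1-yl]-4-[(trimethylsilyl)oxy]cyclopent-2-en-1-one | CCCCC/C=C\C[C@@]1(O[Si](C)(C)C)C=C(Br)C(=O)C1
F3 | step 7 | lithium (3S)-5-bromo-3-[(2Z)-oct-2-en-1-yl]-3-[(trimethylsilyl)oxy]cyclopenta-1,4-dien-1-olate | [Li+].CCCCC/C=C\C[C@@]1(O[Si](C)(C)C)C=C(Br)C([O-])=C1
F4 | step 7 | methyl (5E,7R)-7-[(1S,5S)-3-bromo-5-[(2Z)-oct-2-en-1-yl]-2-oxo-5-[(trimethylsilyl)oxy]cyclopent-3-en-1-yl]-7-hydroxyhept-5-enoate | CCCCC/C=C\C[C@@]1(O[Si](C)(C)C)C=C(Br)C(=O)[C@H]1[C@H](O)/C=C/CCCC(=O)OC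
F5 | step 8 | methyl (5E,7E)-7-[(5R)-5-(acetyloxy)-3-bromo-5-[(2Z)-oct-2-en-1-yl]-2-oxocyclopent-3-en-1-ylidene]hept-5-enoate | CCCCC/C=C\C[C@@]1(OC(C)=O)C=C(Br)C(=O)/C1=C/C=C/CCCC(=O)OC
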